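Cuts (ring A = diol ring; ring B = bromocyclohexanol ring with C-1 carbinol, C-2 CHBr, C-3 CH2, C-4 CH bearing the side chain): first the C-1–CH3 bond of ring B. Next both ring bonds of C-2, which excises "CBr" and leaves a cyclopentene. Then the bond from C-4 to the C(=CH2) linker, and last the ring A C-3–CH2 bond.
Enabling feature: in ring B the brominated C-2 lies between C-1 (a latent ketone) and the C-3 methylene that leads to C-4. The array O–C-1–C-2(Br)–C-3 is the opened form of a 1-siloxy-6,6-dibromobicyclo[3.1.0]hexane, so ring B can grow from a five-membered enol ether plus CBr2.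
Forward order: ring A is taken from (S)-carvone and dressed (steps 1–6). The chain is joined to cyclopent-2-enone (step 7), and the five-membered ring is enlarged to ring B (step 8). Conjugate reduction, methyl addition and desilylation follow (steps 9–11).
Stereochemistry, ring A: C-4 comes from carvone, C-3 from alkylation trans to isopropenyl, C-1 from nucleophilic epoxidation anti to isopropenyl, and C-2 from axial hydride attack on the alpha-ketol.
Stereochemistry, ring B: C-4 is set by (R)-BINAP/rhodium catalyst control. C-2 is set by axial protonation of the bromo enolate (Br equatorial), and C-1 by equatorial methyl attack (OH axial, syn to Br).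
Key step: step 8
Assumption: the SMILES is read as (1S,2S,3R,4S) in ring A (all substituents equatorial except the axial 1-methyl) and (1S,2R,4R) in ring B (Br, CH3 and side chain equatorial, OH axial, a syn bromohydrin); the sense of induction of (R)-BINAP follows the usual model for cyclic enones, and the antipodal ligand would be used if it proved opposite.

Step 1
Reactants: 1 (S)-(+)-carvone; 2 2,3-dibromopropene
Product: 4 (5S,6R)-6-(2-bromoprop-2-en-1-yl)-2-methyl-5-(prop-1-en-2-yl)cyclohex-2-en-1-one, via lithium dienolate 3 (not isolated)
Conditions: LiN(i-Pr)2 (1.05 equiv), THF, −78 °C; then 2, DMPU, −78 → −20 °C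
Reagents that add atoms: none
Why: Kinetic enolate alkylation, in which LiN(i-Pr)2 removes the alpha′ proton to give the cross-conjugated dienolate 3, which attacks the allylic (not the vinylic) C–Br of 2 from the face anti to the adjacent isopropenyl group, so the new centre is trans (6R) and the vinyl bromide survives as the handle for step 7.

Step 2
Reactants: 4
Product: 5 (1S,3R,4S,6S)-3-(2-bromoprop-2-en-1-yl)-1-methyl-4-(prop-1-en-2-yl)-7-oxabicyclo[4.1.0]heptan-2-one
Conditions: 30% H2O2, NaOH (catalytic), MeOH, 0 °C
Reagents that add atoms: hydrogen peroxide, OO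
Why: Weitz–Scheffer nucleophilic epoxidation, in which hydroperoxide adds only to the electron-poor enone, axially at the beta carbon and anti to the isopropenyl group, so both new C–O bonds (1S,6S) lie on the face opposite to isopropenyl, as required at the methyl-bearing carbinol carbon.

Step 3
Reactants: 5
Product: 7 (1S,2R,3R,4S)-3-(2-bromoprop-2-en-1-yl)-1-methyl-4-(prop-1-en-2-yl)cyclohexane-1,2-diol, via lithium epoxy alkoxide 6 (not isolated)
Conditions: Li[HBEt3] (3.5 equiv), THF, 0 → 23 °C; then H2O
Reagents that add atoms: none
Why: Trialkylborohydride reduction, in which the ketone is reduced first and the bulky, strongly nucleophilic hydride then opens the trisubstituted epoxide by SN2 attack at its secondary carbon only (the flexible monocyclic ring can reach the half-chair needed for anti opening), so the C–O bond at the methyl-bearing carbon keeps its configuration, while the secondary carbinol (drawn for hydride attack anti to the epoxide oxygen) is erased in step 4.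

Step 4
Reactants: 7
Product: 8 (2S,5S,6R)-6-(2-bromoprop-2-en-1-yl)-2-hydroxy-2-methyl-5-(prop-1-en-2-yl)cyclohexan-1-one
Conditions: 2-iodoxybenzoic acid (1.5 equiv), DMSO, 23 °C
Reagents that add atoms: none
Why: 2-Iodoxybenzoic acid oxidation of a 1,2-diol to the alpha-ketol without C–C cleavage, in which only the secondary alcohol can react, so the wrong carbinol centre is removed and the tertiary centre is untouched.

Step 5
Reactants: 8
Product: 9 (1S,2S,3R,4S)-3-(2-bromoprop-2-en-1-yl)-1-methyl-4-(prop-1-en-2-yl)cyclohexane-1,2-diol
Conditions: NaBH4, MeOH, −20 → 0 °C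
Reagents that add atoms: none
Why: Substrate-controlled borohydride reduction, in which the small hydride attacks the carbonyl of the chair of 8 (both side chains equatorial, methyl axial) along the axial trajectory on the face opposite to the axial methyl group, giving the equatorial (2S) alcohol trans to the tertiary hydroxyl.

Step 6
Reactants: 9
Product: 10 (1S,2S,3R,4S)-3-(2-bromoprop-2-en-1-yl)-1-methyl-4-(prop-1-en-2-yl)-1,2-bis(triethylsilyloxy)cyclohexane
Conditions: Et3SiOTf (3 equiv), 2,6-lutidine, CH2Cl2, 0 → 23 °C
Reagents that add atoms: triethylsilyl trifluoromethanesulfonate, CC[Si](CC)(CC)OS(=O)(=O)C(F)(F)F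
Why: Silyl ether formation by a silyl triflate is reactive enough for the tertiary hydroxyl, creates no stereocentre and masks both acidic protons for the organometallic and carbene steps.

Step 7
Reactants: 10; 11 cyclopent-2-en-1-one
Product: 14 1-(trimethylsilyloxy)-(3R)-3-[3-(ring A)prop-1-en-2-yl]cyclopent-1-ene (double bond C-1=C-2; ring A = the (1S,2S,3R,4S) bis-triethylsilyl unit of 10 bound through its 3-CH2), via alkenyllithium 12 (not isolated), via alkenylzinc chloride 13 (not isolated)
Conditions: t-BuLi (2.0 equiv), Et2O, −78 °C; ZnCl2 (THF), −78 → 0 °C; then 11, Me3SiCl (1.5 equiv), [RhCl(C2H4)2]2 (1.5 mol %), (R)-BINAP (3.3 mol %), THF, 20 °C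
Reagents that add atoms: chlorotrimethylsilane, C[Si](C)(C)Cl
Why: Rhodium-catalysed asymmetric conjugate addition of an organozinc halide run in the presence of a chlorosilane, in which the alkenylrhodium species adds to the enone face selected by (R)-BINAP (catalyst control, ring A being too remote to interfere) to set the (3R) centre, and the rhodium enolate is silylated before it can equilibrate, which fixes the enol ether double bond between the former carbonyl carbon and the carbon next to the new centre.

Step 8
Reactants: 14; 15 bromoform
Product: 17 (4R)-2-bromo-4-[3-(ring A)prop-1-en-2-yl]cyclohex-2-en-1-one, via dibromocyclopropane 16 (not isolated)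
Conditions: 15 (1.2 equiv), KOt-Bu (1.15 equiv), pentane, −40 °C; then 2,6-lutidine (1.5 equiv), −40 → 23 °C; aqueous work-up
Reagents that add atoms: none
Why: Alpha-elimination of HBr from 15 gives singlet CBr2, which adds in a concerted [2+1] cheletropic manner to the silyl enol ether C=C of 14, anti to the side chain, and so closes the three-membered ring of 16 (a 1-siloxy-6,6-dibromobicyclo[3.1.0]hexane). On warming, the endo C–Br bond ionises in concert with disrotatory two-electron electrocyclic opening of the ring-fusion C–C bond (cyclopropyl-to-allyl cation, Woodward–Hoffmann–DePuy rule), pushed by the siloxy oxygen and by strain release; no further ring is closed, the five-membered ring becomes the six-membered perimeter, and loss of the silyl group from the oxocarbenium ion gives the 2-bromo enone. The closest known reaction type is the dihalocarbene ring enlargement of cyclic trimethylsilyl enol ethers to 2-halocycloalk-2-enones. No stereocentre is created in 17 (the two bridgeheads of 16, set by anti approach and cis fusion, become sp2), and the (R) methine that carries the side chain takes part in no bond change. Regioselectivity, that is CBr between the carbonyl carbon and the CH next to that methine, is dictated solely by the position of the enol ether double bond fixed in step 7. Chemoselectivity over the two 1,1-disubstituted alkenes relies on the electrophilic carbene preferring the oxygen-donor, trisubstituted, strained alkene and on near-stoichiometric 15, while KOt-Bu as the limiting reagent and the 2,6-lutidine buffer protect the doubly allylic methine and the silyl ethers once enone and Me3SiBr appear.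

Step 9
Reactants: 17
Product: 19 (2R,4R)-2-bromo-4-[3-(ring A)prop-1-en-2-yl]cyclohexan-1-one, via lithium bromo enolate 18 (not isolated)
Conditions: Li[HB(s-Bu)3] (L-Selectride, 1.05 equiv), THF, −78 °C; then AcOH in THF, −78 °C
Reagents that add atoms: none
Why: Conjugate hydride reduction of a beta-unsubstituted cyclohexenone by a trialkylborohydride (the alpha-bromine shields the carbonyl and raises beta-electrophilicity) followed by kinetic protonation of enolate 18 along the axial trajectory of the chair-like transition state with the side chain equatorial, which places H axial and Br equatorial, cis to the side chain (2R).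

Step 10
Reactants: 19
Product: 20 (1S,2R,4R)-2-bromo-1-methyl-4-[3-(ring A)prop-1-en-2-yl]cyclohexan-1-ol (ring A still the bis-triethylsilyl ether)
Conditions: MeLi, anhydrous CeCl3, THF, −78 °C; aqueous NH4Cl at −78 °C
Reagents that add atoms: methyllithium, [Li]C
Why: 1,2-Addition of a weakly basic organocerium reagent to an enolisable alpha-halo ketone, in which the small methyl nucleophile takes the equatorial trajectory on the locked chair (Br and side chain equatorial) to give equatorial CH3 and axial OH (1S), the syn bromohydrin, which lacks an anti-periplanar O/Br pair for epoxide closure, while the cold quench forestalls semipinacol ring contraction of the alkoxide.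

Step 11
Reactants: 20
Product: 21 (1S,2S,3R,4S)-3-{2-[(1R,3R,4S)-3-bromo-4-hydroxy-4-methylcyclohexyl]prop-2-en-1-yl}-1-methyl-4-(prop-1-en-2-yl)cyclohexane-1,2-diol (target)
Conditions: HF·pyridine, pyridine, THF, 0 → 23 °C
Reagents that add atoms: none
Why: Fluoride-mediated cleavage of the two triethylsilyl ethers under mildly acidic, non-basic conditions leaves the base-sensitive bromohydrin, the tertiary alcohols and both 1,1-disubstituted alkenes untouched and changes no stereocentre.

Compound list
1 | (S)-(+)-carvone | CC1=CC[C@@H](CC1=O)C(C)=C | starting material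
2 | 2,3-dibromopropene | C=C(Br)CBr | starting material
3 | lithium cross-conjugated dienolate of carvone | [Li]OC1=C[C@@H](C(=C)C)CC=C1C | intermediate
4 | (5S,6R)-6-(2-bromoallyl)carvone | C=C(Br)C[C@@H]1[C@@H](C(=C)C)CC=C(C)C1=O | intermediate
5 | (1S,3R,4S,6S)-epoxy ketone, oxirane anti to isopropenyl | C=C(Br)C[C@@H]1[C@@H](C(=C)C)C[C@@H]2O[C@]2(C)C1=O | intermediate
6 | lithium alkoxide of the cis epoxy alcohol | C=C(Br)C[C@@H]1[C@@H](C(=C)C)C[C@@H]2O[C@]2(C)[C@@H]1O[Li] | intermediate
7 | (1S,2R,3R,4S)-cis-diol | C=C(Br)C[C@@H]1[C@@H](C(=C)C)CC[C@](C)(O)[C@@H]1O | intermediate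
8 | (2S,5S,6R)-alpha-ketol | C=C(Br)C[C@@H]1[C@@H](C(=C)C)CC[C@](C)(O)C1=O | intermediate
9 | (1S,2S,3R,4S)-trans-diol | C=C(Br)C[C@@H]1[C@@H](C(=C)C)CC[C@](C)(O)[C@H]1O | intermediate
10 | bis(triethylsilyl) ether of 9 | C=C(Br)C[C@@H]1[C@@H](C(=C)C)CC[C@](C)(O[Si](CC)(CC)CC)[C@H]1O[Si](CC)(CC)CC | intermediate
11 | cyclopent-2-en-1-one | O=C1C=CCC1 | starting material
12 | alkenyllithium from 10 | C=C([Li])C[C@@H]1[C@@H](C(=C)C)CC[C@](C)(O[Si](CC)(CC)CC)[C@H]1O[Si](CC)(CC)CC | intermediate
13 | alkenylzinc chloride from 12 | C=C([Zn]Cl)C[C@@H]1[C@@H](C(=C)C)CC[C@](C)(O[Si](CC)(CC)CC)[C@H]1O[Si](CC)(CC)CC | intermediate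
14 | (3R)-3-alkenylcyclopent-1-enyl trimethylsilyl ether | C=C(C[C@@H]1[C@@H](C(=C)C)CC[C@](C)(O[Si](CC)(CC)CC)[C@H]1O[Si](CC)(CC)CC)[C@@H]1CCC(O[Si](C)(C)C)=C1 | intermediate
15 | bromoform | BrC(Br)Br | starting material
16 | 6,6-dibromo-4-alkenyl-1-(trimethylsilyloxy)bicyclo[3.1.0]hexane, cyclopropane anti to the side chain | C=C(C[C@@H]1[C@@H](C(=C)C)CC[C@](C)(O[Si](CC)(CC)CC)[C@H]1O[Si](CC)(CC)CC)[C@@H]1CC[C@]2(O[Si](C)(C)C)[C@H]1C2(Br)Br | intermediate
17 | (4R)-2-bromo-4-alkenylcyclohex-2-en-1-one | C=C(C[C@@H]1[C@@H](C(=C)C)CC[C@](C)(O[Si](CC)(CC)CC)[C@H]1O[Si](CC)(CC)CC)[C@@H]1CCC(=O)C(Br)=C1 | intermediate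
18 | lithium 2-bromo enolate | C=C(C[C@@H]1[C@@H](C(=C)C)CC[C@](C)(O[Si](CC)(CC)CC)[C@H]1O[Si](CC)(CC)CC)[C@@H]1CCC(O[Li])=C(Br)C1 | intermediate
19 | (2R,4R)-cis-2-bromo-4-alkenylcyclohexanone | C=C(C[C@@H]1[C@@H](C(=C)C)CC[C@](C)(O[Si](CC)(CC)CC)[C@H]1O[Si](CC)(CC)CC)[C@@H]1CCC(=O)[C@H](Br)C1 | intermediate
20 | bis(triethylsilyl) ether of the target | C=C(C[C@@H]1[C@@H](C(=C)C)CC[C@](C)(O[Si](CC)(CC)CC)[C@H]1O[Si](CC)(CC)CC)[C@@H]1CC[C@](C)(O)[C@H](Br)C1 | intermediate
21 | CNP0422107.2 | C=C(C[C@@H]1[C@@H](C(=C)C)CC[C@](C)(O)[C@H]1O)[C@@H]1CC[C@](C)(O)[C@H](Br)C1 | target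

Total step count: 11. Longest linear sequence: 11 steps from 1.

Steps most likely to fail

Step 8. The carbene may also add to the two 1,1-disubstituted alkenes. Any alkoxide left when the enone appears may deprotonate the doubly allylic ring B methine, causing epimerisation or migration of the double bond into conjugation. The fallback keeps the one-carbon enlargement of the same enol ether but separates carbon insertion from bromination. It sets out from 14. Furukawa cyclopropanation (Et2Zn, CH2I2, Et2O, 0 °C), whose zinc carbenoid discriminates more strongly in favour of the enol ether, should give the siloxycyclopropane F1. Oxidative opening of its ring-fusion bond with FeCl3 in DMF (Saegusa-type ring enlargement) should give the 3-chloro ketone F2. NaOAc in MeOH should eliminate this to the enone F3. Weitz–Scheffer epoxidation (t-BuOOH, catalytic benzyltrimethylammonium hydroxide, low temperature) should give the epoxy ketone F4. LiBr with Amberlyst 15 should open F4 at the alpha carbon, and the bromohydrin dehydrates, which returns the route at 17.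

Step 9. Hydride may attack the carbonyl in a 1,2 sense, bromide may be lost reductively from the enolate or ketone, and unselective or equilibrating protonation may erode the cis relationship between Br and the side chain. The fallback sets out from 17. Rhodium-catalysed 1,4-hydrosilylation (PhMe2SiH, catalytic RhCl(PPh3)3, benzene, 23–50 °C) should give the isolable 2-bromo silyl enol ether F5. Its separate protodesilylation (AcOH, THF, H2O, 0 °C) should deliver the proton axially at carbon under non-equilibrating conditions and leave the alkyl silyl ethers in place. This comes back to the route at 19.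

Step 7. Transmetallation and insertion of the hindered, alpha-branched alkenyl group at rhodium may be slow. The enolate may be protonated before silylation, which loses the regiochemical information, and facial selectivity may be poor. The fallback gives up catalyst control and relies on separation, which is possible because ring A is enantiopure. It sets out from 12. MgBr2·OEt2 should give the alkenylmagnesium bromide F6. The copper-catalysed, chlorosilane-accelerated conjugate addition (catalytic CuBr·SMe2, Me3SiCl, DMPU, THF, −78 °C) to 11 should give 14 together with its ring B epimer F7. F7 is removed by chromatography on triethylamine-deactivated silica gel, so the fallback comes back to the route at 14.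

Further compounds
F1 | step 8 | 4-alkenyl-1-(trimethylsilyloxy)bicyclo[3.1.0]hexane, cyclopropane anti to the side chain | C=C(C[C@@H]1[C@@H](C(=C)C)CC[C@](C)(O[Si](CC)(CC)CC)[C@H]1O[Si](CC)(CC)CC)[C@@H]1CC[C@]2(O[Si](C)(C)C)[C@H]1C2
F2 | step 8 | 3-chloro-4-alkenylcyclohexanone, chlorine drawn trans to the side chain | C=C(C[C@@H]1[C@@H](C(=C)C)CC[C@](C)(O[Si](CC)(CC)CC)[C@H]1O[Si](CC)(CC)CC)[C@@H]1CCC(=O)C[C@H]1Cl
F3 | step 8 | (4R)-4-alkenylcyclohex-2-en-1-one | C=C(C[C@@H]1[C@@H](C(=C)C)CC[C@](C)(O[Si](CC)(CC)CC)[C@H]1O[Si](CC)(CC)CC)[C@@H]1CCC(=O)C=C1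
F4 | step 8 | 2,3-epoxy-4-alkenylcyclohexanone, oxirane anti to the side chain | C=C(C[C@@H]1[C@@H](C(=C)C)CC[C@](C)(O[Si](CC)(CC)CC)[C@H]1O[Si](CC)(CC)CC)[C@@H]1CCC(=O)[C@H]2O[C@@H]12
F5 | step 9 | 2-bromo-1-[dimethyl(phenyl)silyloxy]-4-alkenylcyclohex-1-ene | C=C(C[C@@H]1[C@@H](C(=C)C)CC[C@](C)(O[Si](CC)(CC)CC)[C@H]1O[Si](CC)(CC)CC)[C@@H]1CCC(O[Si](C)(C)c2ccccc2)=C(Br)C1
F6 | step 7 | alkenylmagnesium bromide from 12 | C=C([Mg]Br)C[C@@H]1[C@@H](C(=C)C)CC[C@](C)(O[Si](CC)(CC)CC)[C@H]1O[Si](CC)(CC)CC
F7 | step 7 | (3S) epimer of 14 | C=C(C[C@@H]1[C@@H](C(=C)C)CC[C@](C)(O[Si](CC)(CC)CC)[C@H]1O[Si](CC)(CC)CC)[C@H]1CCC(O[Si](C)(C)C)=C1
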